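**Plan**

1. Numbering used below (elemane numbering): cyclohexane C5–C10; C10 is quaternary (C14 methyl, C1=C2 vinyl); C9 carries the angelate; C8–O and C7 carry the lactone O–C12(=O)–C11(=C13H2); C6 carries the acetate; C5 carries C4(=C3H2)–C15HO.
2. Enabling feature: the ring bond C9–C10 joins a carbinol carbon to a quaternary carbon bearing a vinyl group, i.e. a homoallylic alcohol O–C9–C10–C1=C2 inside the cyclohexane. Cutting it gives a C9 aldehyde and a (Z)-allylic chloride Cl–C2H2–C1H=C10(CH3)–C5, two electrophiles that are joined by reductive polarity reversal with CrCl2.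
3. Further cuts: C15 oxidation and the C9–O angelate (last); C2–Cl and C6–OAc arise together by acylative opening of a temporary 3,6-dihydro-2H-pyran (O6–C2), itself made by ring-closing metathesis (C1=C10); C5–C6 and C7–C8 are two auxiliary-controlled syn-aldol bonds; C13 comes from a Mannich methylenation.
4. Forward order: γ-lactone (step 2) → C5–C6 chain extension (step 6) → dihydropyran (step 8) → C4 isopropenyl and C13 methylene → pyran opened (step 13) → cyclohexane closed at C9–C10 (step 16) → angelate, then C15 aldehyde.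
5. Stereochemistry: C7/C8 from the (R)-oxazolidinone; C5/C6 from the (S)-oxazolidinone; the pyran ring stores the Z-olefin; C9/C10 from the fused chair transition state of the allylchromium addition, controlled by C5, C7 and C8; the angelate geometry is bought with angelic acid.

Key step: step 16

Assumption: compounds 1, 2, 4, 9, 10 and 26 and all reagents named under Conditions are taken as purchased.

**Step 1**
Reactants: 1 (R)-4-benzyloxazolidin-2-one; 2 methyl 4-chloro-4-oxobutanoate
Product: 3 succinate imide
Conditions: n-BuLi, THF, −78 °C; then 2, −78 → 0 °C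
Reagents that add atoms: none
Why: N-acylation of the lithiated oxazolidinone by an acid chloride is the standard entry to an Evans imide and forms no stereocentre.

**Step 2**
Reactants: 3 succinate imide; 4 2-[(tert-butyldiphenylsilyl)oxy]acetaldehyde
Product: 6 trans-lactone imide, via syn-aldol adduct 5 (not isolated)
Conditions: Bu2BOTf, i-Pr2NEt, CH2Cl2, −78 → 0 °C; 4, −78 → 0 °C; pH 7 buffer, MeOH, H2O2, 0 °C; then PPTS (cat.), toluene, 60 °C
Reagents that add atoms: none
Why: Evans syn-aldol reaction: only the imide is enolised to its Z-boron enolate, which adds through a Zimmerman–Traxler chair with the (R)-benzyl group blocking one face, setting C7 and C8 syn, and the γ-hydroxy ester then closes under mild acid to the trans-γ-lactone (first ring).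

**Step 3**
Reactants: 6 trans-lactone imide
Product: 7 lactone thioester
Conditions: EtSH, n-BuLi, THF, 0 °C
Reagents that add atoms: ethanethiol, CCS
Why: Thiolate transacylation cleaves the exocyclic imide carbonyl chemoselectively beside the lactone and releases the auxiliary without touching C7.

**Step 4**
Reactants: 7 lactone thioester
Product: 8 lactone aldehyde
Conditions: Et3SiH, 10% Pd/C, acetone, rt
Reagents that add atoms: none
Why: The Fukuyama reduction of a thioester stops at the aldehyde under neutral conditions, so the epimerisable β-acyloxy aldehyde centre C7 should be preserved.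

**Step 5**
Reactants: 9 (S)-4-benzyloxazolidin-2-one; 10 3-methylbut-2-enoyl chloride
Product: 11 senecioyl imide
Conditions: n-BuLi, THF, −78 °C; then 10, −78 → 0 °C
Reagents that add atoms: none
Why: Same N-acylation as in step 1; no stereocentre is formed.

**Step 6**
Reactants: 11 senecioyl imide; 8 lactone aldehyde
Product: 12 aldol adduct
Conditions: Bu2BOTf, Et3N, CH2Cl2, −78 → 0 °C; 8, −78 → 0 °C; pH 7 buffer, MeOH, H2O2, 0 °C
Reagents that add atoms: none
Why: Evans syn-aldol reaction of a dienolate (deconjugative aldol): γ-deprotonation gives the Z-boron dienolate, which bonds through its α-carbon in a chair transition state, so the (S)-benzyl auxiliary sets C5 and C6 (syn, isopropenyl as α-substituent); this sense should be matched with the anti-Felkin preference of Z-enolates toward the α-branched aldehyde.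

**Step 7**
Reactants: 12 aldol adduct
Product: 13 O-allyl ether
Conditions: allyl 2,2,2-trichloroacetimidate, TfOH (cat.), cyclohexane/CH2Cl2, 0 °C → rt
Reagents that add atoms: allyl 2,2,2-trichloroacetimidate, C=CCOC(=N)C(Cl)(Cl)Cl
Why: Acid-catalysed trichloroacetimidate O-alkylation etherifies the hindered C6–OH without forming an alkoxide, which avoids retro-aldol cleavage and translactonisation of the β-hydroxy imide.

**Step 8**
Reactants: 13 O-allyl ether
Product: 14 dihydropyran imide
Conditions: second-generation Grubbs catalyst (H2IMes)(PCy3)Cl2Ru=CHPh (5 mol %), CH2Cl2 (0.01 M), 40 °C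
Reagents that add atoms: none
Why: Ring-closing metathesis of the O-allyl and isopropenyl groups should give the 3,6-dihydro-2H-pyran (second, temporary ring), whose trisubstituted C10=C1 bond is necessarily Z and which masks both the C6 oxygen and the future allylic halide.

**Step 9**
Reactants: 14 dihydropyran imide
Product: 15 dihydropyran thioester
Conditions: EtSH, n-BuLi, THF, 0 °C
Reagents that add atoms: ethanethiol, CCS
Why: Thiolate cleavage of the hindered imide as in step 3; the weakly basic thiolate should not enolise C5.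

**Step 10**
Reactants: 15 dihydropyran thioester
Product: 16 methyl ketone
Conditions: Me2CuLi (from CuI and MeLi), Et2O, −78 → −40 °C
Reagents that add atoms: lithium dimethylcuprate, [Li+].C[Cu-]C
Why: A Gilman cuprate converts a thioester into a ketone without over-addition and leaves the lactone, allyl ether and silyl ether alone; the non-basic reagent avoids enolisation at C5.

**Step 11**
Reactants: 16 methyl ketone
Product: 17 isopropenyl dihydropyran
Conditions: Zn, CH2Br2, TiCl4, THF/CH2Cl2, 0 °C → rt
Reagents that add atoms: dibromomethane, BrCBr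
Why: The Lombardo methylenation is non-basic and ketone-selective, so the enolisable β-alkoxy ketone should become the C4 isopropenyl group without epimerisation or β-elimination at C5 and without attack on the lactone.

**Step 12**
Reactants: 17 isopropenyl dihydropyran
Product: 20 α-methylene lactone, via Mannich base 18 (not isolated), via ammonium iodide 19 (not isolated)
Conditions: LiN(i-Pr)2, THF, −78 °C; Me2N=CH2 I (Eschenmoser's salt), −78 °C → rt; MeI, MeOH, rt; aq. NaHCO3, CH2Cl2, rt
Reagents that add atoms: Eschenmoser's salt, C=[N+](C)C.[I-]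
Why: Mannich α-methylenation of a γ-lactone (enolate aminomethylation, N-methylation, elimination of trimethylamine); the lactone α-CH2 is the only acidic site left.

**Step 13**
Reactants: 20 α-methylene lactone
Product: 21 (Z)-allylic chloride acetate
Conditions: AcCl, ZnCl2 (cat.), 2,6-di-tert-butyl-4-methylpyridine, CH2Cl2, 0 °C
Reagents that add atoms: acetyl chloride, CC(Cl)=O
Why: Acylative cleavage of a cyclic ether by an acyl chloride and a zinc halide: O-acetylation of the ring oxygen gives an acyloxonium ion that chloride opens by SN2 attack at the primary allylic carbon C2, leaving the acetate on C6 and carrying the Z-olefin of the ring into the open chain.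

**Step 14**
Reactants: 21 (Z)-allylic chloride acetate
Product: 22 primary alcohol
Conditions: HF·pyridine, pyridine, THF, 0 °C → rt
Reagents that add atoms: none
Why: Buffered fluoride cleavage of the primary silyl ether should spare the acetate, the allylic chloride and the α-methylene lactone.

**Step 15**
Reactants: 22 primary alcohol
Product: 23 chloro aldehyde
Conditions: Dess–Martin periodinane, CH2Cl2, 0 °C → rt
Reagents that add atoms: none
Why: The Dess–Martin oxidation gives the α-acyloxy aldehyde under non-nucleophilic conditions compatible with the allylic chloride; the crude aldehyde is used at once.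

**Step 16**
Reactants: 23 chloro aldehyde
Product: 25 cyclohexanol, via allylchromium dichloride 24 (not isolated)
Conditions: CrCl2 (8 equiv), LiI (0.5 equiv), THF/DMPU (10:1), 0.005 M, slow addition of 23, rt; aq. NH4Cl
Reagents that add atoms: none
Why: Two equivalents of divalent chromium reduce the allylic chloride (after exchange to the iodide) to the σ-allyl species 24 of trivalent chromium, a polarity reversal that turns the electrophilic C2 terminus into a nucleophile whose γ-carbon C10 attacks the electrophilic C9 aldehyde; the closest known reaction type is the intramolecular Nozaki–Hiyama–Kishi allylation with a γ,γ-disubstituted allyl halide. The cyclohexane closes by 6-exo-trig attack on the carbonyl, through a Zimmerman–Traxler chair (Cr, O, C9, C10, C1, C2) cis-fused to the chair of the forming carbocycle. In that carbocyclic chair the trans-lactone spans C7/C8 diequatorially and the C5 isopropenyl group is equatorial, so only one chair is open and it fixes the faces of both C9 and C10 relative to C5, C7 and C8. The Z-olefin stored by the former dihydropyran places C5 cis to the CH2Cr carbon, hence axial in the Zimmerman–Traxler chair; this puts the C10 methyl axial and the new vinyl equatorial on the carbocycle (C10) and the C9 oxygen axial, cis to the vinyl and trans to the methyl (C9). The step needs chemoselectivity for the aldehyde over the lactone, acetate and enoate (allylchromium reagents add only to aldehydes), γ- over α-attack (α-attack would give an eight-membered ring) and retention of the Z-allyl geometry. The last is secured by the slow E/Z exchange of γ,γ-disubstituted allylchromium reagents and by fast six-ring closure at high dilution.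

**Step 17**
Reactants: 25 cyclohexanol; 26 angelic acid
Product: 28 angelate, via mixed anhydride 27 (not isolated)
Conditions: 26, 2,4,6-trichlorobenzoyl chloride, Et3N, toluene, rt; then 25, 80 °C
Reagents that add atoms: none
Why: Yamaguchi-type esterification through the mixed 2,4,6-trichlorobenzoic anhydride without a nucleophilic catalyst should acylate the hindered axial C9–OH while keeping the Z-geometry of the angelate.

**Step 18**
Reactants: 28 angelate
Product: 30 target CNP0252310.1, via allylic alcohol 29 (not isolated)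
Conditions: SeO2 (0.5 equiv), t-BuOOH, CH2Cl2, rt; filter; then MnO2, CH2Cl2, rt
Reagents that add atoms: tert-butyl hydroperoxide, CC(C)(C)OO
Why: Allylic oxidation with SeO2 (ene reaction, then [2,3]-sigmatropic shift) should functionalise the methyl of the isopropenyl group, the only electron-rich alkene with allylic hydrogens (the vinyl group has none, the enoates are deactivated); MnO2 then oxidises the primary allylic alcohol, and any of it already over-oxidised converges on the same enal.

**Compound list**

1 | (R)-4-benzyloxazolidin-2-one | O=C1N[C@H](Cc2ccccc2)CO1 | starting material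
2 | methyl 4-chloro-4-oxobutanoate | COC(=O)CCC(Cl)=O | starting material
3 | succinate imide: (R)-4-benzyl-3-(4-methoxy-4-oxobutanoyl)oxazolidin-2-one | COC(=O)CCC(=O)N1[C@H](Cc2ccccc2)COC1=O | intermediate
4 | 2-[(tert-butyldiphenylsilyl)oxy]acetaldehyde | O=CCO[Si](c1ccccc1)(c1ccccc1)C(C)(C)C | starting material
5 | syn-aldol adduct: methyl (3R,4R)-3-[(R)-4-benzyl-2-oxooxazolidine-3-carbonyl]-5-[(tert-butyldiphenylsilyl)oxy]-4-hydroxypentanoate | COC(=O)C[C@@H](C(=O)N1[C@H](Cc2ccccc2)COC1=O)[C@@H](O)CO[Si](c1ccccc1)(c1ccccc1)C(C)(C)C | intermediate (not isolated)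
6 | trans-lactone imide: (R)-4-benzyl-3-[(2R,3R)-2-{[(tert-butyldiphenylsilyl)oxy]methyl}-5-oxotetrahydrofuran-3-carbonyl]oxazolidin-2-one | O=C1C[C@@H](C(=O)N2[C@H](Cc3ccccc3)COC2=O)[C@H](CO[Si](c2ccccc2)(c2ccccc2)C(C)(C)C)O1 | intermediate
7 | lactone thioester: S-ethyl (2R,3R)-2-{[(tert-butyldiphenylsilyl)oxy]methyl}-5-oxotetrahydrofuran-3-carbothioate | O=C1C[C@@H](C(=O)SCC)[C@H](CO[Si](c2ccccc2)(c2ccccc2)C(C)(C)C)O1 | intermediate
8 | lactone aldehyde: (2R,3R)-2-{[(tert-butyldiphenylsilyl)oxy]methyl}-5-oxotetrahydrofuran-3-carbaldehyde | O=C1C[C@@H](C=O)[C@H](CO[Si](c2ccccc2)(c2ccccc2)C(C)(C)C)O1 | intermediate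
9 | (S)-4-benzyloxazolidin-2-one | O=C1N[C@@H](Cc2ccccc2)CO1 | starting material
10 | 3-methylbut-2-enoyl chloride | CC(C)=CC(Cl)=O | starting material
11 | senecioyl imide: (S)-4-benzyl-3-(3-methylbut-2-enoyl)oxazolidin-2-one | CC(C)=CC(=O)N1[C@@H](Cc2ccccc2)COC1=O | intermediate
12 | aldol adduct: (S)-4-benzyl-3-{(2S)-2-[(R)-[(2R,3S)-2-{[(tert-butyldiphenylsilyl)oxy]methyl}-5-oxotetrahydrofuran-3-yl](hydroxy)methyl]-3-methylbut-3-enoyl}oxazolidin-2-one | C=C(C)[C@H](C(=O)N1[C@@H](Cc2ccccc2)COC1=O)[C@H](O)[C@@H]1CC(=O)O[C@H]1CO[Si](c1ccccc1)(c1ccccc1)C(C)(C)C | intermediate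
13 | O-allyl ether: the C6 allyl ether of 12 (same configuration at all centres) | C=C(C)[C@H](C(=O)N1[C@@H](Cc2ccccc2)COC1=O)[C@H](OCC=C)[C@@H]1CC(=O)O[C@H]1CO[Si](c1ccccc1)(c1ccccc1)C(C)(C)C | intermediate
14 | dihydropyran imide: (S)-4-benzyl-3-{(2R,3S)-2-[(2R,3S)-2-{[(tert-butyldiphenylsilyl)oxy]methyl}-5-oxotetrahydrofuran-3-yl]-4-methyl-3,6-dihydro-2H-pyran-3-carbonyl}oxazolidin-2-one (2,3-trans) | CC1=CCO[C@H]([C@@H]2CC(=O)O[C@H]2CO[Si](c2ccccc2)(c2ccccc2)C(C)(C)C)[C@H]1C(=O)N1[C@@H](Cc2ccccc2)COC1=O | intermediate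
15 | dihydropyran thioester: S-ethyl (2R,3S)-2-[(2R,3S)-2-{[(tert-butyldiphenylsilyl)oxy]methyl}-5-oxotetrahydrofuran-3-yl]-4-methyl-3,6-dihydro-2H-pyran-3-carbothioate | CC1=CCO[C@H]([C@@H]2CC(=O)O[C@H]2CO[Si](c2ccccc2)(c2ccccc2)C(C)(C)C)[C@H]1C(=O)SCC | intermediate
16 | methyl ketone: (4S,5R)-4-[(2R,3S)-3-acetyl-4-methyl-3,6-dihydro-2H-pyran-2-yl]-5-{[(tert-butyldiphenylsilyl)oxy]methyl}dihydrofuran-2(3H)-one | CC1=CCO[C@H]([C@@H]2CC(=O)O[C@H]2CO[Si](c2ccccc2)(c2ccccc2)C(C)(C)C)[C@H]1C(C)=O | intermediate
17 | isopropenyl dihydropyran: (4S,5R)-5-{[(tert-butyldiphenylsilyl)oxy]methyl}-4-[(2S,3S)-4-methyl-3-(prop-1-en-2-yl)-3,6-dihydro-2H-pyran-2-yl]dihydrofuran-2(3H)-one | CC1=CCO[C@H]([C@@H]2CC(=O)O[C@H]2CO[Si](c2ccccc2)(c2ccccc2)C(C)(C)C)[C@H]1C(C)=C | intermediate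
18 | Mannich base: 3-[(dimethylamino)methyl] derivative of 17 at the lactone α-carbon (epimers at that carbon) | CC1=CCO[C@H]([C@@H]2C(CN(C)C)C(=O)O[C@H]2CO[Si](c2ccccc2)(c2ccccc2)C(C)(C)C)[C@H]1C(C)=C | intermediate (not isolated)
19 | ammonium iodide: N-methylated trimethylammonium iodide of 18 | CC1=CCO[C@H]([C@@H]2C(C[N+](C)(C)C)C(=O)O[C@H]2CO[Si](c2ccccc2)(c2ccccc2)C(C)(C)C)[C@H]1C(C)=C.[I-] | intermediate (not isolated)
20 | α-methylene lactone: (4S,5R)-5-{[(tert-butyldiphenylsilyl)oxy]methyl}-3-methylidene-4-[(2S,3S)-4-methyl-3-(prop-1-en-2-yl)-3,6-dihydro-2H-pyran-2-yl]dihydrofuran-2(3H)-one | CC1=CCO[C@H]([C@@H]2C(=C)C(=O)O[C@H]2CO[Si](c2ccccc2)(c2ccccc2)C(C)(C)C)[C@H]1C(C)=C | intermediate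
21 | (Z)-allylic chloride acetate: (1S,2S,3Z)-1-[(2R,3S)-2-{[(tert-butyldiphenylsilyl)oxy]methyl}-4-methylidene-5-oxotetrahydrofuran-3-yl]-5-chloro-3-methyl-2-(prop-1-en-2-yl)pent-3-en-1-yl acetate | ClC/C=C(/C)[C@@H]([C@H](OC(C)=O)[C@@H]1C(=C)C(=O)O[C@H]1CO[Si](c1ccccc1)(c1ccccc1)C(C)(C)C)C(C)=C | intermediate
22 | primary alcohol: (1S,2S,3Z)-5-chloro-1-[(2R,3S)-2-(hydroxymethyl)-4-methylidene-5-oxotetrahydrofuran-3-yl]-3-methyl-2-(prop-1-en-2-yl)pent-3-en-1-yl acetate | ClC/C=C(/C)[C@@H]([C@H](OC(C)=O)[C@@H]1C(=C)C(=O)O[C@H]1CO)C(C)=C | intermediate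
23 | chloro aldehyde: (1S,2S,3Z)-5-chloro-1-[(2R,3S)-2-formyl-4-methylidene-5-oxotetrahydrofuran-3-yl]-3-methyl-2-(prop-1-en-2-yl)pent-3-en-1-yl acetate | ClC/C=C(/C)[C@@H]([C@H](OC(C)=O)[C@@H]1C(=C)C(=O)O[C@H]1C=O)C(C)=C | intermediate
24 | allylchromium dichloride: the (Z)-σ-allyl complex of trivalent chromium formed from 23 at C2 (solvent ligands omitted) | Cl[Cr](Cl)C/C=C(/C)[C@@H]([C@H](OC(C)=O)[C@@H]1C(=C)C(=O)O[C@H]1C=O)C(C)=C | intermediate (not isolated)
25 | cyclohexanol: (3aS,4S,5S,6S,7S,7aR)-6-ethenyl-7-hydroxy-6-methyl-3-methylidene-2-oxo-5-(prop-1-en-2-yl)octahydro-1-benzofuran-4-yl acetate | C=C[C@]1(C)[C@H](O)[C@@H]2OC(=O)C(=C)[C@H]2[C@@H](OC(C)=O)[C@H]1C(C)=C | intermediate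
26 | angelic acid: (2Z)-2-methylbut-2-enoic acid | C/C=C(/C)C(=O)O | starting material
27 | mixed anhydride: (2Z)-2-methylbut-2-enoic 2,4,6-trichlorobenzoic anhydride | C/C=C(/C)C(=O)OC(=O)c1c(Cl)cc(Cl)cc1Cl | intermediate (not isolated)
28 | angelate: (3aS,4S,5S,6S,7S,7aR)-4-acetoxy-6-ethenyl-6-methyl-3-methylidene-2-oxo-5-(prop-1-en-2-yl)octahydro-1-benzofuran-7-yl (2Z)-2-methylbut-2-enoate | C=C[C@]1(C)[C@H](OC(=O)/C(C)=C\C)[C@@H]2OC(=O)C(=C)[C@H]2[C@@H](OC(C)=O)[C@H]1C(C)=C | intermediate
29 | allylic alcohol: (3aS,4S,5S,6S,7S,7aR)-4-acetoxy-6-ethenyl-5-(3-hydroxyprop-1-en-2-yl)-6-methyl-3-methylidene-2-oxooctahydro-1-benzofuran-7-yl (2Z)-2-methylbut-2-enoate | C=C[C@]1(C)[C@H](OC(=O)/C(C)=C\C)[C@@H]2OC(=O)C(=C)[C@H]2[C@@H](OC(C)=O)[C@H]1C(=C)CO | intermediate (not isolated)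
30 | CNP0252310.1: (3aS,4S,5R,6S,7S,7aR)-4-acetoxy-6-ethenyl-6-methyl-3-methylidene-2-oxo-5-(3-oxoprop-1-en-2-yl)octahydro-1-benzofuran-7-yl (2Z)-2-methylbut-2-enoate | C=C[C@]1(C)[C@H](OC(=O)/C(C)=C\C)[C@@H]2OC(=O)C(=C)[C@H]2[C@@H](OC(C)=O)[C@H]1C(=C)C=O | target

**Step count**

Total: 18 steps. Longest linear sequence: 17 steps (steps 1–4 and 6–18; step 5 is a one-step branch).

**Steps most likely to fail**

Step 16 (key ring closure). The allylchromium intermediate, or the chloride before it, may lose its Z-geometry through the tertiary σ-allyl isomer. The E-isomer would pass through a trans-fused transition state and give the C9 epimer; a slow closure would also allow intermolecular coupling. The fallback sets out from 22 and replaces the chromium reagent by a configurationally stable allylboronate. Miyaura-type borylation of the allylic chloride (B2pin2, Pd2(dba)3 cat., DMSO, 50 °C) should give the (Z)-allylboronate alcohol F1, the geometry being held because syn/anti exchange would need a tertiary σ-allylpalladium species. Dess–Martin oxidation then gives the boronate aldehyde F2, which on warming in toluene should close by thermal intramolecular allylboration through the same closed chair transition state, stereospecifically. Aqueous work-up returns the route at 25.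

Step 13 (acylative opening of the dihydropyran). Acyl transfer to the silyl ether oxygen, HCl addition or Lewis-acid acylation at the isopropenyl group, and ionisation of the acyloxonium ion to an allyl cation with loss of the Z-geometry may all compete. The fallback sets out from 20 and separates ether cleavage from acylation. Me2BBr (CH2Cl2, −78 °C, trace Et3N) should cleave the allylic C2–O bond by SN2 attack at low temperature in the presence of the silyl ether, giving after work-up the bromo alcohol F3. Acetylation (Ac2O, Sc(OTf)3 cat., MeCN, −20 °C) gives the bromo acetate F4, and halide exchange (LiCl, acetone, rt) returns the route at 21.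

Step 17 (angeloylation). The axial C9–OH next to the quaternary C10 may be acylated only slowly, and forcing conditions may isomerise the activated angelate to the tiglate. The fallback sets out from 25 and builds the Z-olefin after acylation. Esterification with 2-[bis(2,2,2-trifluoroethoxy)phosphoryl]propanoic acid (N,N'-diisopropylcarbodiimide, DMAP, CH2Cl2), a non-conjugated and more electrophilic acyl donor, should give the phosphonate ester F5. A Still–Gennari olefination with acetaldehyde (KN(SiMe3)2, 18-crown-6, THF, −78 °C) then forms the Z-trisubstituted enoate and returns the route at 28.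

**Further compounds**

F1 | step 16 | (Z)-allylboronate alcohol: (1S,2S,3Z)-1-[(2R,3S)-2-(hydroxymethyl)-4-methylidene-5-oxotetrahydrofuran-3-yl]-3-methyl-2-(prop-1-en-2-yl)-5-(4,4,5,5-tetramethyl-1,3,2-dioxaborolan-2-yl)pent-3-en-1-yl acetate | CC1(C)OB(C/C=C(/C)[C@@H]([C@H](OC(C)=O)[C@@H]2C(=C)C(=O)O[C@H]2CO)C(C)=C)OC1(C)C
F2 | step 16 | boronate aldehyde: the 2-formyl analogue of F1 | CC1(C)OB(C/C=C(/C)[C@@H]([C@H](OC(C)=O)[C@@H]2C(=C)C(=O)O[C@H]2C=O)C(C)=C)OC1(C)C
F3 | step 13 | bromo alcohol: (4S,5R)-4-[(1S,2S,3Z)-5-bromo-1-hydroxy-3-methyl-2-(prop-1-en-2-yl)pent-3-en-1-yl]-5-{[(tert-butyldiphenylsilyl)oxy]methyl}-3-methylidenedihydrofuran-2(3H)-one | BrC/C=C(/C)[C@@H]([C@H](O)[C@@H]1C(=C)C(=O)O[C@H]1CO[Si](c1ccccc1)(c1ccccc1)C(C)(C)C)C(C)=C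
F4 | step 13 | bromo acetate: the bromide analogue of 21 | BrC/C=C(/C)[C@@H]([C@H](OC(C)=O)[C@@H]1C(=C)C(=O)O[C@H]1CO[Si](c1ccccc1)(c1ccccc1)C(C)(C)C)C(C)=C
F5 | step 17 | phosphonate ester: the C9 2-[bis(2,2,2-trifluoroethoxy)phosphoryl]propanoate of 25 (epimers at the phosphonate α-carbon) | C=C[C@]1(C)[C@H](OC(=O)C(C)P(=O)(OCC(F)(F)F)OCC(F)(F)F)[C@@H]2OC(=O)C(=C)[C@H]2[C@@H](OC(C)=O)[C@H]1C(C)=C
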